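Ring B is not bought as an arene but grown from a 2-pyranone. Its substitution (aroyl at C1', oxygen at C2' and C4', carbon branch at C6', hydrogen at C3' and C5') maps atom for atom onto a 5-aroyl-4-methoxy-6-alkyl-2-pyranone plus the two carbons of a ketene acetal. One thermal operation forms C5'–C6' and C3'–C4', expels CO2 and methanol, and delivers the fully substituted benzophenone. The precursor is the 2-pyranone carrying the ring A aroyl group at C5, methoxy at C4 and a 2-silyloxyethyl chain at C6. This chain later becomes the CH2 bridge and C6 of ring C, which is closed through an acylketene.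

Key step: step 8

Remark on the chemistry: the target is taken as the 4-hydroxy-2-pyranone tautomer drawn and has no stereocentre. Ring A is the propyl-bearing ring, ring B (primed locants, C1' bearing the ketone) is the central ring, and ring C is the pyranone.

Step 1
Reactants: 1 5-propylbenzene-1,3-diol
Product: 2 1,3-dimethoxy-5-propylbenzene
Conditions: MeI (2.5 equiv), K2CO3 (3 equiv), acetone, reflux
Reagents that add atoms: iodomethane, CI
Why: Williamson ether synthesis, in which both phenoxides of 1 are alkylated by SN2 attack on MeI and no other site of 1 competes.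

Step 2
Reactants: 2 1,3-dimethoxy-5-propylbenzene
Product: 3 1-(2,4-dimethoxy-6-propylphenyl)ethan-1-one
Conditions: Ac2O (1.5 equiv), Sc(OTf)3 (10 mol %), MeNO2, 50 °C
Reagents that add atoms: acetic anhydride, CC(=O)OC(C)=O
Why: Friedel–Crafts acylation under catalytic metal triflate activation, in which the acylium equivalent attacks C4 of 2 (para to one methoxy group, ortho to the other) rather than the C2 site wedged between both methoxy groups, the product is deactivated towards a second acylation, and the absence of a stoichiometric aluminium halide spares the ortho methyl ether.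

Step 3
Reactants: 4 methyl 3-hydroxypropanoate
Product: 5 methyl 3-[(triisopropylsilyl)oxy]propanoate
Conditions: TIPSCl (1.1 equiv), imidazole (2.2 equiv), DMF, rt
Reagents that add atoms: chlorotriisopropylsilane, CC(C)[Si](Cl)(C(C)C)C(C)C
Why: Imidazole-promoted silylation of a primary alcohol, with the triisopropylsilyl group chosen because it must outlast amide bases, the HCl of step 6 and the heat of step 8.

Step 4
Reactants: 5 methyl 3-[(triisopropylsilyl)oxy]propanoate
Product: 6 N-methoxy-N-methyl-3-[(triisopropylsilyl)oxy]propanamide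
Conditions: MeNH(OMe)·HCl (1.5 equiv), i-PrMgCl (3.0 equiv), THF, −20 → 0 °C
Reagents that add atoms: N,O-dimethylhydroxylamine hydrochloride, CNOC.Cl
Why: Weinreb amide formation by ester aminolysis with the magnesium amide generated in the flask, a protocol in routine use on beta-silyloxy esters because acyl substitution at low temperature is faster than alpha-deprotonation.

Step 5
Reactants: 3 1-(2,4-dimethoxy-6-propylphenyl)ethan-1-one; 6 N-methoxy-N-methyl-3-[(triisopropylsilyl)oxy]propanamide
Product: 8 1-(2,4-dimethoxy-6-propylphenyl)-5-[(triisopropylsilyl)oxy]pentane-1,3-dione (largely enolised), via lithium enolate 7 (not isolated)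
Conditions: 3, LiN(SiMe3)2 (2.2 equiv), THF, −78 °C; 6 (1.2 equiv), −78 → 0 °C; cold 1 M HCl
Reagents that add atoms: none
Why: Claisen-type C-acylation of a ketone lithium enolate by a Weinreb amide, whose alpha protons are too weakly acidic for 7 or the silazide to trigger E1cB loss of silanolate (the weakness of the corresponding methyl ester), while the second equivalent of base stores 8 as its inert chelated diketonate until the quench.

Step 6
Reactants: 8 1-(2,4-dimethoxy-6-propylphenyl)-5-[(triisopropylsilyl)oxy]pentane-1,3-dione; 9 malonyl dichloride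
Product: 11 5-(2,4-dimethoxy-6-propylbenzoyl)-4-hydroxy-6-{2-[(triisopropylsilyl)oxy]ethyl}-2H-pyran-2-one, via triacylmethane acid chloride 10 (not isolated)
Conditions: 9 (1.05 equiv), CH2Cl2 (dilute), 0 → 40 °C, slow argon sweep to carry off HCl
Reagents that add atoms: none
Why: Malonyl dichloride annulation of an enolised 1,3-diketone to a 5-acyl-4-hydroxy-2-pyranone (C-acylation at the central carbon, then enol O-acylation), in which the di-ortho-substituted aroyl group of 10 is the carbonyl twisted out of the chelated enol plane, so the alkanoyl oxygen should close the lactone and place the chain at C6 and the aroyl group at C5.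

Step 7
Reactants: 11 5-(2,4-dimethoxy-6-propylbenzoyl)-4-hydroxy-6-{2-[(triisopropylsilyl)oxy]ethyl}-2H-pyran-2-one
Product: 12 5-(2,4-dimethoxy-6-propylbenzoyl)-4-methoxy-6-{2-[(triisopropylsilyl)oxy]ethyl}-2H-pyran-2-one
Conditions: MeOH (1.5 equiv), PPh3 (1.3 equiv), DIAD (1.3 equiv), THF, 0 °C → rt
Reagents that add atoms: methanol, CO
Why: Mitsunobu etherification, in which the vinylogous acid 11 protonates the betaine and its O4 anion attacks the methyl group of the methoxyphosphonium ion, giving the 4-methoxy-2-pyranone under neutral conditions that cannot provoke base-induced loss of silanol from the C6 chain.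

Step 8
Reactants: 12 5-(2,4-dimethoxy-6-propylbenzoyl)-4-methoxy-6-{2-[(triisopropylsilyl)oxy]ethyl}-2H-pyran-2-one; 13 1,1-dimethoxyethene
Product: 16 (2,4-dimethoxy-6-propylphenyl)(2,4-dimethoxy-6-{2-[(triisopropylsilyl)oxy]ethyl}phenyl)methanone, via bridged lactone adduct 14 (not isolated), via cyclohexadiene ketal 15 (not isolated)
Conditions: 13 (10 equiv), mesitylene, sealed tube (base-washed glass), 140 °C
Reagents that add atoms: none
Why: Inverse-electron-demand Diels–Alder reaction of an acyl-activated 2-pyranone with a ketene acetal, a known way to aryl methyl ethers: the diene C3=C4–C5=C6 of 12, its LUMO lowered by the lactone carbonyl and the 5-aroyl group, adds the electron-rich alkene 13 in a concerted but strongly asynchronous [4+2] process to give 14. Ring B is therefore closed by an intermolecular [4+2] cycloaddition that makes C6–CH2 (C6'–C5') and C3–C(OMe)2 (C3'–C4'), after which 14 expels CO2 by retro-Diels–Alder reaction and diene 15 aromatises by loss of methanol. The selectivity needed is regiochemical: the nucleophilic CH2 of 13 has to bond to C6, which is the beta carbon of the aroyl enone as well as the delta carbon of the dienoate, while the developing dimethoxycarbenium carbon pairs with C3, the enol-ether carbon made nucleophilic by the 4-methoxy group, so both polarisations in 12 point the same way. Capture of the same polarised array through the aroyl oxygen (hetero-Diels–Alder mode) would be reversible, whereas loss of CO2 is not, so material should drain towards 16. The two bridgehead stereocentres of 14 are fixed relative to each other by the bicycle, are formed as a racemate and vanish on aromatisation, so no stereocontrol is required. The silyl ether, the aryl ethers and the shielded ketone are inert under the neutral thermal conditions.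

Step 9
Reactants: 16 (2,4-dimethoxy-6-propylphenyl)(2,4-dimethoxy-6-{2-[(triisopropylsilyl)oxy]ethyl}phenyl)methanone
Product: 17 [2-(2-hydroxyethyl)-4,6-dimethoxyphenyl](2,4-dimethoxy-6-propylphenyl)methanone
Conditions: TBAF (1.5 equiv), AcOH (1.5 equiv), THF, rt → 40 °C
Reagents that add atoms: none
Why: Fluoride-induced desilylation driven by formation of the Si–F bond, with acetic acid buffering the medium so that no free alkoxide sits next to the ketone.

Step 10
Reactants: 17 [2-(2-hydroxyethyl)-4,6-dimethoxyphenyl](2,4-dimethoxy-6-propylphenyl)methanone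
Product: 18 2-[2-(2,4-dimethoxy-6-propylbenzoyl)-3,5-dimethoxyphenyl]acetic acid
Conditions: TEMPO (20 mol %), PhI(OAc)2 (2.5 equiv), MeCN/H2O 1:1, rt
Reagents that add atoms: water, O
Why: TEMPO/PhI(OAc)2 oxoammonium oxidation in aqueous acetonitrile carries the primary alcohol through the aldehyde hydrate to the acid without active chlorine or strong acid, so the electron-rich rings and the benzylic CH2 stay untouched.

Step 11
Reactants: 18 2-[2-(2,4-dimethoxy-6-propylbenzoyl)-3,5-dimethoxyphenyl]acetic acid; 19 2,2,6-trimethyl-4H-1,3-dioxin-4-one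
Product: 22 6-{3-[2-(2,4-dimethoxy-6-propylbenzoyl)-3,5-dimethoxyphenyl]-2-oxopropyl}-2,2-dimethyl-4H-1,3-dioxin-4-one, via acyl imidazole 20 (not isolated), via lithium dienolate 21 (not isolated)
Conditions: 18, CDI (1.1 equiv), THF, rt; added to 21 [19 (3.5 equiv), LiN(SiMe3)2 (3.5 equiv), THF, −78 °C]; −78 → −40 °C; cold 1 M HCl
Reagents that add atoms: none
Why: Gamma-selective C-acylation of the dioxinone (vinylogous ester) lithium dienolate by an acyl imidazole, in which surplus 21 absorbs the N–H of liberated imidazole and the acidic CH2 of 22, and the ketone flanked by four ortho substituents is too shielded to be attacked.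

Step 12
Reactants: 22 6-{3-[2-(2,4-dimethoxy-6-propylbenzoyl)-3,5-dimethoxyphenyl]-2-oxopropyl}-2,2-dimethyl-4H-1,3-dioxin-4-one
Product: 24 6-{[2-(2,4-dimethoxy-6-propylbenzoyl)-3,5-dimethoxyphenyl]methyl}-4-hydroxy-2H-pyran-2-one, via acylketene 23 (not isolated)
Conditions: toluene (0.02 M), 110 °C
Reagents that add atoms: none
Why: Retro-hetero-Diels–Alder fragmentation of the dioxinone releases acetone and acylketene 23, whose ketene carbon is captured by the enol oxygen of the 5-ketone in a six-membered lactonisation, the standard thermal route to 6-substituted 4-hydroxy-2-pyranones.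

Step 13
Reactants: 24 6-{[2-(2,4-dimethoxy-6-propylbenzoyl)-3,5-dimethoxyphenyl]methyl}-4-hydroxy-2H-pyran-2-one
Product: 25 6-{[2-(2,4-dihydroxy-6-propylbenzoyl)-3,5-dihydroxyphenyl]methyl}-4-hydroxy-2H-pyran-2-one (target)
Conditions: BBr3 (12 equiv), CH2Cl2, −78 °C → rt; ice-water
Reagents that add atoms: none
Why: BBr3 cleavage of aryl methyl ethers (borate formation, then SN2 attack of bromide on methyl), in which the two ethers ortho to the ketone go first with chelation assistance, excess reagent at room temperature takes the two para ethers, and ring C, the ketone and the alkyl groups offer no bond that BBr3 cleaves.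

Compound list
1 | 5-propylbenzene-1,3-diol | CCCc1cc(O)cc(O)c1 | starting material
2 | 1,3-dimethoxy-5-propylbenzene | CCCc1cc(OC)cc(OC)c1 | intermediate
3 | 1-(2,4-dimethoxy-6-propylphenyl)ethan-1-one | CCCc1cc(OC)cc(OC)c1C(C)=O | intermediate
4 | methyl 3-hydroxypropanoate | COC(=O)CCO | starting material
5 | methyl 3-[(triisopropylsilyl)oxy]propanoate | COC(=O)CCO[Si](C(C)C)(C(C)C)C(C)C | intermediate
6 | N-methoxy-N-methyl-3-[(triisopropylsilyl)oxy]propanamide | CON(C)C(=O)CCO[Si](C(C)C)(C(C)C)C(C)C | intermediate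
7 | lithium 1-(2,4-dimethoxy-6-propylphenyl)ethen-1-olate (not isolated) | CCCc1cc(OC)cc(OC)c1C(=C)O[Li] | intermediate
8 | 1-(2,4-dimethoxy-6-propylphenyl)-5-[(triisopropylsilyl)oxy]pentane-1,3-dione | CCCc1cc(OC)cc(OC)c1C(=O)CC(=O)CCO[Si](C(C)C)(C(C)C)C(C)C | intermediate
9 | malonyl dichloride | O=C(Cl)CC(=O)Cl | starting material
10 | 4-(2,4-dimethoxy-6-propylbenzoyl)-3,5-dioxo-7-[(triisopropylsilyl)oxy]heptanoyl chloride (not isolated) | CCCc1cc(OC)cc(OC)c1C(=O)C(C(=O)CC(=O)Cl)C(=O)CCO[Si](C(C)C)(C(C)C)C(C)C | intermediate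
11 | 5-(2,4-dimethoxy-6-propylbenzoyl)-4-hydroxy-6-{2-[(triisopropylsilyl)oxy]ethyl}-2H-pyran-2-one | CCCc1cc(OC)cc(OC)c1C(=O)c1c(O)cc(=O)oc1CCO[Si](C(C)C)(C(C)C)C(C)C | intermediate
12 | 5-(2,4-dimethoxy-6-propylbenzoyl)-4-methoxy-6-{2-[(triisopropylsilyl)oxy]ethyl}-2H-pyran-2-one | CCCc1cc(OC)cc(OC)c1C(=O)c1c(OC)cc(=O)oc1CCO[Si](C(C)C)(C(C)C)C(C)C | intermediate
13 | 1,1-dimethoxyethene | C=C(OC)OC | starting material
14 | 6-(2,4-dimethoxy-6-propylbenzoyl)-5,8,8-trimethoxy-1-{2-[(triisopropylsilyl)oxy]ethyl}-2-oxabicyclo[2.2.2]oct-5-en-3-one (racemic, not isolated) | CCCc1cc(OC)cc(OC)c1C(=O)C1=C(OC)C2C(=O)OC1(CCO[Si](C(C)C)(C(C)C)C(C)C)CC2(OC)OC | intermediate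
15 | (2,4-dimethoxy-6-propylphenyl)(4,4,6-trimethoxy-2-{2-[(triisopropylsilyl)oxy]ethyl}cyclohexa-1,5-dien-1-yl)methanone (not isolated) | CCCc1cc(OC)cc(OC)c1C(=O)C1=C(CCO[Si](C(C)C)(C(C)C)C(C)C)CC(OC)(OC)C=C1OC | intermediate
16 | (2,4-dimethoxy-6-propylphenyl)(2,4-dimethoxy-6-{2-[(triisopropylsilyl)oxy]ethyl}phenyl)methanone | CCCc1cc(OC)cc(OC)c1C(=O)c1c(OC)cc(OC)cc1CCO[Si](C(C)C)(C(C)C)C(C)C | intermediate
17 | [2-(2-hydroxyethyl)-4,6-dimethoxyphenyl](2,4-dimethoxy-6-propylphenyl)methanone | CCCc1cc(OC)cc(OC)c1C(=O)c1c(OC)cc(OC)cc1CCO | intermediate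
18 | 2-[2-(2,4-dimethoxy-6-propylbenzoyl)-3,5-dimethoxyphenyl]acetic acid | CCCc1cc(OC)cc(OC)c1C(=O)c1c(OC)cc(OC)cc1CC(=O)O | intermediate
19 | 2,2,6-trimethyl-4H-1,3-dioxin-4-one | CC1=CC(=O)OC(C)(C)O1 | starting material
20 | 2-[2-(2,4-dimethoxy-6-propylbenzoyl)-3,5-dimethoxyphenyl]-1-(1H-imidazol-1-yl)ethan-1-one (not isolated) | CCCc1cc(OC)cc(OC)c1C(=O)c1c(OC)cc(OC)cc1CC(=O)n1ccnc1 | intermediate
21 | lithium 2,2-dimethyl-6-methylidene-6H-1,3-dioxin-4-olate (not isolated) | C=C1C=C(O[Li])OC(C)(C)O1 | intermediate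
22 | 6-{3-[2-(2,4-dimethoxy-6-propylbenzoyl)-3,5-dimethoxyphenyl]-2-oxopropyl}-2,2-dimethyl-4H-1,3-dioxin-4-one | CCCc1cc(OC)cc(OC)c1C(=O)c1c(OC)cc(OC)cc1CC(=O)CC1=CC(=O)OC(C)(C)O1 | intermediate
23 | 6-[2-(2,4-dimethoxy-6-propylbenzoyl)-3,5-dimethoxyphenyl]hex-1-ene-1,3,5-trione (acylketene, not isolated) | CCCc1cc(OC)cc(OC)c1C(=O)c1c(OC)cc(OC)cc1CC(=O)CC(=O)C=C=O | intermediate
24 | 6-{[2-(2,4-dimethoxy-6-propylbenzoyl)-3,5-dimethoxyphenyl]methyl}-4-hydroxy-2H-pyran-2-one | CCCc1cc(OC)cc(OC)c1C(=O)c1c(OC)cc(OC)cc1Cc1cc(O)cc(=O)o1 | intermediate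
25 | 6-{[2-(2,4-dihydroxy-6-propylbenzoyl)-3,5-dihydroxyphenyl]methyl}-4-hydroxy-2H-pyran-2-one | CCCc1cc(O)cc(O)c1C(=O)c1c(O)cc(O)cc1Cc1cc(O)cc(=O)o1 | target

Total step count: 13. Longest linear sequence: 11 steps (1, 2, 5–13; the branch 3, 4, 5–13 is equally long).

Steps most likely to fail

Step 8. The donor methoxy group at C4 and the fully substituted C6 may slow the cycloaddition. Oligomerisation of the ketene acetal, or thermal loss of silanol from the side chain, could then win. In the fallback ring B comes from a purchased arene and the diaryl ketone is made by carbonyl addition. It sets out from 2 and comes back at 16. Vilsmeier–Haack formylation of 2 (POCl3, DMF) should give 2,4-dimethoxy-6-propylbenzaldehyde F1. Commercial 2-(3,5-dimethoxyphenyl)ethanol is silylated (TIPSCl, imidazole) to [2-(3,5-dimethoxyphenyl)ethoxy]triisopropylsilane F2. Bromination para to a methoxy group (NBS, MeCN, 0 °C) gives [2-(2-bromo-3,5-dimethoxyphenyl)ethoxy]triisopropylsilane F3. Exchange with n-BuLi (THF, −78 °C) gives (2,4-dimethoxy-6-{2-[(triisopropylsilyl)oxy]ethyl}phenyl)lithium F4. This adds to F1 to give the racemic (2,4-dimethoxy-6-propylphenyl)(2,4-dimethoxy-6-{2-[(triisopropylsilyl)oxy]ethyl}phenyl)methanol F5. Oxidation with Dess–Martin periodinane then gives 16.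

Step 6. Three processes threaten this step:
- lactone closure through the aroyl oxygen in place of the alkanoyl oxygen;
- a second annulation of the product at O4/C3 by surplus bis-acid chloride;
- acid-induced loss of the silyl ether under the HCl evolved.

The fallback builds the pyranone from a keto ester, which has only one ketone oxygen, and attaches ring A afterwards. It sets out from 6 (and uses 9 and 2) and comes back at 12. Allyl acetate is deprotonated (LiN(SiMe3)2, THF, −78 °C) to the lithium enolate of allyl acetate F6. Acylation of F6 by 6 gives allyl 3-oxo-5-[(triisopropylsilyl)oxy]pentanoate F7. Annulation with 9 can then give only allyl 4-hydroxy-2-oxo-6-{2-[(triisopropylsilyl)oxy]ethyl}-2H-pyran-5-carboxylate F8. Mitsunobu methylation as in step 7 gives allyl 4-methoxy-2-oxo-6-{2-[(triisopropylsilyl)oxy]ethyl}-2H-pyran-5-carboxylate F9. Deallylation with Pd(PPh3)4 and morpholine gives 4-methoxy-2-oxo-6-{2-[(triisopropylsilyl)oxy]ethyl}-2H-pyran-5-carboxylic acid F10. Trifluoroacetic anhydride in CH2Cl2 converts this into the mixed trifluoroacetic anhydride F11. F11 acylates 2 in a Friedel–Crafts reaction at the same ring position as in step 2 to give 12.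

Step 11. Three processes threaten this step:
- proton transfer from the acidic benzylic CH2 of the acyl imidazole to the dienolate;
- attack through the alpha carbon of the dienolate;
- capture of the activated acyl group by the neighbouring ketone oxygen.

The fallback replaces acylation by aldol addition and oxidation, so no activated acid is needed. It sets out from 17 and comes back at 22. Dess–Martin oxidation of 17 gives 2-[2-(2,4-dimethoxy-6-propylbenzoyl)-3,5-dimethoxyphenyl]acetaldehyde F12. Dienolate 21 adds to it through its gamma carbon (THF, −78 °C) to give the racemic 6-{3-[2-(2,4-dimethoxy-6-propylbenzoyl)-3,5-dimethoxyphenyl]-2-hydroxypropyl}-2,2-dimethyl-4H-1,3-dioxin-4-one F13. A second Dess–Martin oxidation then gives 22.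

Further compounds
F1 | step 8 | 2,4-dimethoxy-6-propylbenzaldehyde | CCCc1cc(OC)cc(OC)c1C=O
F2 | step 8 | [2-(3,5-dimethoxyphenyl)ethoxy]triisopropylsilane | COc1cc(CCO[Si](C(C)C)(C(C)C)C(C)C)cc(OC)c1
F3 | step 8 | [2-(2-bromo-3,5-dimethoxyphenyl)ethoxy]triisopropylsilane | COc1cc(OC)c(Br)c(CCO[Si](C(C)C)(C(C)C)C(C)C)c1
F4 | step 8 | (2,4-dimethoxy-6-{2-[(triisopropylsilyl)oxy]ethyl}phenyl)lithium | COc1cc(OC)c([Li])c(CCO[Si](C(C)C)(C(C)C)C(C)C)c1
F5 | step 8 | (2,4-dimethoxy-6-propylphenyl)(2,4-dimethoxy-6-{2-[(triisopropylsilyl)oxy]ethyl}phenyl)methanol (racemic) | CCCc1cc(OC)cc(OC)c1C(O)c1c(OC)cc(OC)cc1CCO[Si](C(C)C)(C(C)C)C(C)C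
F6 | step 6 | lithium enolate of allyl acetate | C=CCOC(=C)O[Li]
F7 | step 6 | allyl 3-oxo-5-[(triisopropylsilyl)oxy]pentanoate | C=CCOC(=O)CC(=O)CCO[Si](C(C)C)(C(C)C)C(C)C
F8 | step 6 | allyl 4-hydroxy-2-oxo-6-{2-[(triisopropylsilyl)oxy]ethyl}-2H-pyran-5-carboxylate | C=CCOC(=O)c1c(O)cc(=O)oc1CCO[Si](C(C)C)(C(C)C)C(C)C
F9 | step 6 | allyl 4-methoxy-2-oxo-6-{2-[(triisopropylsilyl)oxy]ethyl}-2H-pyran-5-carboxylate | C=CCOC(=O)c1c(OC)cc(=O)oc1CCO[Si](C(C)C)(C(C)C)C(C)C
F10 | step 6 | 4-methoxy-2-oxo-6-{2-[(triisopropylsilyl)oxy]ethyl}-2H-pyran-5-carboxylic acid | OC(=O)c1c(OC)cc(=O)oc1CCO[Si](C(C)C)(C(C)C)C(C)C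
F11 | step 6 | 4-methoxy-2-oxo-6-{2-[(triisopropylsilyl)oxy]ethyl}-2H-pyran-5-carboxylic trifluoroacetic anhydride | O=C(OC(=O)C(F)(F)F)c1c(OC)cc(=O)oc1CCO[Si](C(C)C)(C(C)C)C(C)C
F12 | step 11 | 2-[2-(2,4-dimethoxy-6-propylbenzoyl)-3,5-dimethoxyphenyl]acetaldehyde | CCCc1cc(OC)cc(OC)c1C(=O)c1c(OC)cc(OC)cc1CC=O
F13 | step 11 | 6-{3-[2-(2,4-dimethoxy-6-propylbenzoyl)-3,5-dimethoxyphenyl]-2-hydroxypropyl}-2,2-dimethyl-4H-1,3-dioxin-4-one (racemic) | CCCc1cc(OC)cc(OC)c1C(=O)c1c(OC)cc(OC)cc1CC(O)CC1=CC(=O)OC(C)(C)O1
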